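## Retrosynthetic overview

1. The angelate and the C16 alcohol are unmasked last (Yamaguchi acylation of the 6α-OH, then PMB removal). C12–C13 is cut to a C12 Grignard reagent and a 4-(PMB-oxy)but-2-enyl bromide, joined by copper-catalysed enantioselective SN2' alkylation that sets C13.
2. The 6α,8α-diol is traced to a C7=C8 alkene (allylic oxidation at C6, Luche reduction, hydroxyl-directed epoxidation, hydride opening). C9–C11 is traced to a Johnson–Claisen rearrangement of a 7β-allylic alcohol, made from the ring B enone by epoxidation and Wharton transposition.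
3. Ring A (C1, C2, C3, C4, C5, C10) is opened at C3–C4: an iron-hydride HAT-initiated 6-endo radical (Giese) cyclisation of an isopropenyl group onto a 2-(phenylsulfonyl)allyl arm.
4. Feature carrying the strategy: the decalin is cis-fused (H5 and the C10 methyl syn) with the quaternary gem-dimethyl carbon C4 bonded to C5. Ring B (C5–C10 with the C8 methyl) is therefore a carvone ring whose isopropenyl carbon becomes C4 and whose alpha' carbon becomes C10.
5. Ring order: ring B is bought as (S)-carvone, ring A is closed by the radical step, then the side chain (C11–C12, then C13–C16) and the ester are attached.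

Key step: step 4

Remark: the target is read as a 5β-H (cis-fused) labdane with 10β-CH3, 9β side chain, 6α-angelate, 8α-OH and (13R) configuration. Bicyclic compounds carry labdane numbering (C1–C10 decalin, C11–C16 side chain, C17 on C8, C20 on C10), β being the face of the C10 methyl. "Core" means the 4,4,8,10-tetramethyl-cis-decalin with 5β-H and 10β-CH3. Monocyclic compounds 1–7 carry cyclohexenone numbering (ring C5 becomes labdane C5, ring C6 becomes C10, ring C2 becomes C8).

## Route

Step 1
Reactants: 1 (S)-(+)-carvone; 2 2,3-dibromopropene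
Product: 4 (5S,6R)-6-(2-bromoprop-2-en-1-yl)-2-methyl-5-(prop-1-en-2-yl)cyclohex-2-en-1-one (bromoallyl trans to isopropenyl), via lithium dienolate 3 (not isolated)
Conditions: LiN(iPr)2 (1.05 equiv), THF, −78 °C; then 2 (1.2 equiv), −78 → −20 °C
Reagents that add atoms: lithium diisopropylamide, [Li]N(C(C)C)C(C)C (its lithium stays only in enolate 3)
Why: kinetic alpha'-deprotonation gives the cross-conjugated dienolate, which is C-alkylated by the allylic bromide of 2 mainly anti to the isopropenyl group (enolate alkylation); any epimer at this carbon is harmless because step 2 re-enolises it.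

Step 2
Reactants: 4 trans-6-(2-bromoallyl)carvone
Product: 6 (5R,6S)-6-(2-bromoprop-2-en-1-yl)-2,6-dimethyl-5-(prop-1-en-2-yl)cyclohex-2-en-1-one (6-methyl trans and bromoallyl cis to isopropenyl), via lithium enolate 5 (not isolated)
Conditions: LiN(iPr)2 (1.1 equiv), THF, −78 °C; then MeI (3 equiv), DMPU, −78 → 0 °C
Reagents that add atoms: iodomethane, CI; lithium diisopropylamide, [Li]N(C(C)C)C(C)C (its lithium stays only in enolate 5)
Why: the tetrasubstituted enolate should be methylated on the face anti to the neighbouring isopropenyl group, which allylic strain holds pseudoaxial, so the methyl (future C20) ends trans and the bromoallyl arm cis to isopropenyl (second enolate alkylation, which fixes the later cis ring fusion).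

Step 3
Reactants: 6 6-(2-bromoallyl)-6-methylcarvone
Product: 7 (5R,6S)-2,6-dimethyl-6-[2-(phenylsulfonyl)prop-2-en-1-yl]-5-(prop-1-en-2-yl)cyclohex-2-en-1-one
Conditions: PhSO2Na (2 equiv), CuI (10 mol%), MeNHCH2CH2NHMe (20 mol%), DMSO, 90 °C
Reagents that add atoms: sodium benzenesulfinate, [Na+].[O-]S(=O)c1ccccc1
Why: cuprous-catalysed Ullmann-type C–S coupling of the alkenyl bromide with the sulfinate should replace Br by PhSO2 on the intact 1,1-disubstituted alkene, and it is placed here because a vinyl sulfone would not survive the two enolate steps.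

Step 4
Reactants: 7 sulfonylallyl carvone
Product: 8 2-(phenylsulfonyl)-core-7-en-9-one (cis-fused, both C2 epimers)
Conditions: Fe(acac)3 (0.5 equiv), PhSiH3 (2.5 equiv), EtOH/HOCH2CH2OH (5:1), high dilution, 60 °C
Reagents that add atoms: none
Why: The iron hydride generated from Fe(acac)3 and PhSiH3 should transfer a hydrogen atom to the CH2 terminus of the electron-rich isopropenyl group, and the tertiary C4 radical then adds to the unsubstituted terminus (C3) of the 2-sulfonylallyl arm, after which the alpha-sulfonyl radical at C2 is reduced by ferrous iron and protonated by ethanol. The closest known reaction type is the iron-hydride HAT reductive olefin coupling (radical Giese addition of 1,1-disubstituted alkenes to vinyl sulfones and enones), used here intramolecularly. Ring A (C1, C2, C3, C4, C5, C10) closes in the 6-endo-trig mode, favoured because the radical-stabilising sulfone sits on the internal alkene carbon, whereas 5-exo closure would join two fully substituted carbons and leave an unstabilised primary radical. The only new stereocentre, C2, is uncontrolled and irrelevant since the sulfone is removed in step 8, while the cis ring fusion follows from the cis arms on C5 and C10 set in steps 1 and 2. The step needs hydrogen-atom transfer to the isopropenyl group and not to the enone or vinyl sulfone, which the higher electron density of that alkene secures, and the ring B enone cannot trap the C4 radical in any workable ring size.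

Step 5
Reactants: 8 bicyclic sulfonyl enone
Product: 9 7β,8β-epoxy-2-(phenylsulfonyl)-core-9-one (8α-CH3)
Conditions: 30% aq. H2O2 (5 equiv), NaOH (0.3 equiv), MeOH, 0 °C → rt
Reagents that add atoms: hydrogen peroxide, OO
Why: Weitz–Scheffer nucleophilic epoxidation, in which hydroperoxide should add to C7 on the β face, anti to the C4 substituent on C5 (the same trans preference carvone shows), and the enolate closes the epoxide on that face.

Step 6
Reactants: 9 epoxy ketone
Product: 11 2-(phenylsulfonyl)-core-8-en-7β-ol, via epoxy hydrazone 10 (not isolated)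
Conditions: N2H4·H2O (3 equiv), AcOH (0.5 equiv), MeOH, 0 °C → rt
Reagents that add atoms: hydrazine hydrate, NN.O (its nitrogen stays only in hydrazone 10)
Why: Wharton transposition, in which the hydrazone opens the epoxide to a vinyl diazene that loses N2, moving the alkene to C8=C9 while the C7–O bond is never broken, so the carbinol keeps the β configuration.

Step 7
Reactants: 11 7β-allylic alcohol; 12 trimethyl orthoacetate
Product: 14 methyl [2-(phenylsulfonyl)-core-7-en-9β-yl]acetate (9α-H), via ketene acetal 13 (not isolated)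
Conditions: 12 (10 equiv), EtCO2H (0.1 equiv), xylene, 140 °C, MeOH distilled off
Reagents that add atoms: none
Why: Johnson–Claisen [3,3] rearrangement of the ketene acetal is suprafacial on the ring, so the 7β C–O bond is exchanged for a 9β C–C bond (C11–C12 arm cis to the C10 methyl) and the alkene returns to C7=C8.

Step 8
Reactants: 14 sulfonyl ester
Product: 15 methyl 13,14,15,16-tetranor-5β-labd-7-en-12-oate
Conditions: Mg turnings (excess), cat. HgCl2, MeOH, rt → 50 °C
Reagents that add atoms: none
Why: single-electron reductive desulfonylation should cleave the C2–S bond of either epimer to the same CH2 and leave the isolated trisubstituted alkene and the methyl ester (in methanol) untouched.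

Step 9
Reactants: 15 Δ7 ester
Product: 16 methyl 6-oxo-13,14,15,16-tetranor-5β-labd-7-en-12-oate
Conditions: CrO3 (15 equiv), 3,5-dimethylpyrazole (15 equiv), CH2Cl2, −20 °C; silica filtration, used at once
Reagents that add atoms: chromium trioxide, O=[Cr](=O)=O
Why: allylic oxidation with the CrO3–3,5-dimethylpyrazole complex should convert the ring methylene C6 into the ketone conjugated with C7=C8 (the other allylic site C9 is a hindered methine beside quaternary C10), and base-free handling keeps C5 and C9 from epimerising through the enol or dienol.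

Step 10
Reactants: 16 7-en-6-one
Product: 17 methyl 6α-hydroxy-13,14,15,16-tetranor-5β-labd-7-en-12-oate
Conditions: NaBH4 (1.5 equiv), CeCl3·7H2O (1.2 equiv), MeOH, −78 °C
Reagents that add atoms: none
Why: Luche 1,2-reduction, in which hydride should enter from the β face because the quaternary C4 with its two methyls and ring A flank the carbonyl on the α side, giving the 6α-alcohol cold enough to leave C5 and the ester unchanged.

Step 11
Reactants: 17 6α-allylic alcohol
Product: 18 methyl 7α,8α-epoxy-6α-hydroxy-13,14,15,16-tetranor-5β-labdan-12-oate (8β-CH3)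
Conditions: VO(acac)2 (5 mol%), t-BuOOH (1.5 equiv), CH2Cl2, 0 °C → rt
Reagents that add atoms: tert-butyl hydroperoxide, CC(C)(C)OO
Why: vanadium-catalysed hydroxyl-directed epoxidation delivers oxygen to C7=C8 from the face of the 6α-OH, so the epoxide is α and the C17 methyl is pushed β.

Step 12
Reactants: 18 epoxy alcohol ester
Product: 19 13,14,15,16-tetranor-5β-labdane-6α,8α,12-triol
Conditions: LiAlH4 (excess), THF, 0 °C → reflux; aq. NaOH work-up
Reagents that add atoms: none
Why: hydride should open the trisubstituted epoxide by SN2 attack at the secondary carbon C7 from the β face, leaving the oxygen on C8 as the tertiary 8α-alcohol, while the same reagent reduces the ester to the C12 primary alcohol.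

Step 13
Reactants: 19 triol
Product: 20 6α,8α,12-tris(triethylsilyloxy)-13,14,15,16-tetranor-5β-labdane
Conditions: Et3SiOTf (4 equiv), 2,6-lutidine (6 equiv), CH2Cl2, −78 → 0 °C
Reagents that add atoms: triethylsilyl trifluoromethanesulfonate, CC[Si](CC)(CC)OS(=O)(=O)C(F)(F)F
Why: the silyl triflate silylates primary, hindered secondary and tertiary hydroxyls alike, and capping O8 before C12 is activated forestalls the 5-exo-tet closure to the 8,12-tetrahydrofuran that a free 8α-OH would give.

Step 14
Reactants: 20 tris(silyl) ether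
Product: 21 6α,8α-bis(triethylsilyloxy)-13,14,15,16-tetranor-5β-labdan-12-ol
Conditions: PPTS (0.2 equiv), MeOH/CH2Cl2 (1:5), −10 °C, stopped at consumption of 20
Reagents that add atoms: none
Why: acid-catalysed methanolysis of silyl ethers is governed by steric access, so the primary C12 ether should go well before the hindered secondary C6 and tertiary C8 ethers (selective desilylation).

Step 15
Reactants: 21 primary alcohol
Product: 22 12-bromo-6α,8α-bis(triethylsilyloxy)-13,14,15,16-tetranor-5β-labdane
Conditions: CBr4 (1.3 equiv), PPh3 (1.4 equiv), 2,6-lutidine (0.5 equiv), CH2Cl2, 0 °C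
Reagents that add atoms: carbon tetrabromide, BrC(Br)(Br)Br
Why: Appel reaction, in which bromide displaces the primary alkoxyphosphonium by SN2 under near-neutral conditions that both silyl ethers tolerate.

Step 16
Reactants: 23 (E)-1,4-dibromobut-2-ene
Product: 24 (E)-1-bromo-4-[(4-methoxybenzyl)oxy]but-2-ene
Conditions: 4-MeOC6H4CH2OH (1 equiv), NaH (1 equiv), THF, 0 °C; added to 23 (3 equiv), THF, 0 °C → rt
Reagents that add atoms: 4-methoxybenzyl alcohol, COc1ccc(CO)cc1
Why: Williamson etherification with the dibromide in excess should stop at monosubstitution, and SN2 at the primary allylic carbon keeps the E alkene.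

Step 17
Reactants: 22 C12 bromide; 24 PMB-oxybutenyl bromide
Product: 26 (13R)-16-[(4-methoxybenzyl)oxy]-6α,8α-bis(triethylsilyloxy)-5β-labd-14-ene, via Grignard reagent 25 (not isolated)
Conditions: Mg turnings, Et2O, 35 °C; solution added over 2 h to 24 (1.3 equiv), CuBr·SMe2 (5 mol%), Taniaphos (1-[(dimethylamino)(2-diphenylphosphinophenyl)methyl]-2-(diphenylphosphino)ferrocene, 6 mol%), CH2Cl2, −78 °C
Reagents that add atoms: magnesium, [Mg] (stays only in Grignard reagent 25)
Why: copper-catalysed enantioselective allylic alkylation, in which the alkylcopper species carrying the chiral ferrocenyl diphosphine adds SN2' to the gamma carbon of the allylic bromide to give the branched terminal alkene; C13 is set by the ligand enantiomer (to be assigned on a simple alkyl Grignard model) because the substrate stereocentres are too remote to interfere.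

Step 18
Reactants: 26 bis(silyl) ether
Product: 27 (13R)-16-[(4-methoxybenzyl)oxy]-5β-labd-14-ene-6α,8α-diol
Conditions: HF·pyridine, pyridine, THF, 0 °C → rt
Reagents that add atoms: none
Why: fluoride-driven Si–O cleavage removes both triethylsilyl groups and leaves the PMB ether and the terminal alkene untouched.

Step 19
Reactants: 27 6α,8α-diol; 28 angelic acid
Product: 30 (13R)-8α-hydroxy-16-[(4-methoxybenzyl)oxy]-5β-labd-14-en-6α-yl (Z)-2-methylbut-2-enoate, via mixed anhydride 29 (not isolated)
Conditions: 28 (3 equiv), 2,4,6-Cl3C6H2COCl (3 equiv), Et3N (3 equiv), toluene, rt; then 27, toluene, 80 °C, no DMAP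
Reagents that add atoms: 2,4,6-trichlorobenzoyl chloride, O=C(Cl)c1c(Cl)cc(Cl)cc1Cl (its atoms stay only in anhydride 29)
Why: Yamaguchi esterification, in which the secondary 6α-OH attacks the less hindered angeloyl carbonyl of the mixed anhydride; without a nucleophilic amine catalyst there is no reversible conjugate addition to isomerise Z to E, and the tertiary 8-OH is too hindered to react.

Step 20
Reactants: 30 PMB-protected angelate
Product: 31 target CNP0177054.1, (13R)-8α,16-dihydroxy-5β-labd-14-en-6α-yl (Z)-2-methylbut-2-enoate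
Conditions: DDQ (1.3 equiv), CH2Cl2/pH 7 phosphate buffer (10:1), 0 °C
Reagents that add atoms: none
Why: oxidative PMB cleavage by hydride abstraction from the electron-rich benzylic position and hydrolysis of the oxocarbenium ion, to which the terminal alkene, the angelate and the tertiary alcohol are inert.

## Compound list

1 | (S)-(+)-carvone, (5S)-2-methyl-5-(prop-1-en-2-yl)cyclohex-2-en-1-one | O=C1C[C@@H](C(C)=C)CC=C1C | starting material
2 | 2,3-dibromopropene | C=C(Br)CBr | starting material
3 | lithium cross-conjugated dienolate of 1 (O–C1=C6) | [Li]OC1=C[C@@H](C(C)=C)CC=C1C | intermediate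
4 | (5S,6R)-6-(2-bromoprop-2-en-1-yl)-2-methyl-5-(prop-1-en-2-yl)cyclohex-2-en-1-one | O=C1[C@H](CC(Br)=C)[C@@H](C(C)=C)CC=C1C | intermediate
5 | lithium enolate of 4 (O–C1=C6, tetrasubstituted) | [Li]OC1=C(CC(Br)=C)[C@@H](C(C)=C)CC=C1C | intermediate
6 | (5R,6S)-6-(2-bromoprop-2-en-1-yl)-2,6-dimethyl-5-(prop-1-en-2-yl)cyclohex-2-en-1-one | O=C1[C@@](C)(CC(Br)=C)[C@@H](C(C)=C)CC=C1C | intermediate
7 | (5R,6S)-2,6-dimethyl-6-[2-(phenylsulfonyl)prop-2-en-1-yl]-5-(prop-1-en-2-yl)cyclohex-2-en-1-one | O=C1[C@@](C)(CC(=C)S(=O)(=O)c2ccccc2)[C@@H](C(C)=C)CC=C1C | intermediate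
8 | 2-(phenylsulfonyl)-4,4,8,10-tetramethyl-cis-decal-7-en-9-one (5β-H, 10β-CH3, C2 epimers) | O=C1[C@@]2(C)CC(S(=O)(=O)c3ccccc3)CC(C)(C)[C@H]2CC=C1C | intermediate
9 | 7β,8β-epoxy-2-(phenylsulfonyl)-4,4,8,10-tetramethyl-cis-decalin-9-one (5β-H, 10β-CH3, 8α-CH3) | O=C1[C@@]2(C)CC(S(=O)(=O)c3ccccc3)CC(C)(C)[C@H]2C[C@@H]4O[C@]14C | intermediate
10 | hydrazone of epoxy ketone 9 | NN=C1[C@@]2(C)CC(S(=O)(=O)c3ccccc3)CC(C)(C)[C@H]2C[C@@H]4O[C@]14C | intermediate
11 | 2-(phenylsulfonyl)-4,4,8,10-tetramethyl-cis-decal-8-en-7β-ol (5β-H, 10β-CH3) | CC1=C[C@@]2(C)CC(S(=O)(=O)c3ccccc3)CC(C)(C)[C@H]2C[C@@H]1O | intermediate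
12 | trimethyl orthoacetate | CC(OC)(OC)OC | starting material
13 | 7β-(1-methoxyvinyl) ether of 11 (ketene acetal) | CC1=C[C@@]2(C)CC(S(=O)(=O)c3ccccc3)CC(C)(C)[C@H]2C[C@@H]1OC(=C)OC | intermediate
14 | methyl [2-(phenylsulfonyl)-4,4,8,10-tetramethyl-cis-decal-7-en-9β-yl]acetate (5β-H, 9α-H, 10β-CH3) | COC(=O)C[C@@H]1[C@@]2(C)CC(S(=O)(=O)c3ccccc3)CC(C)(C)[C@H]2CC=C1C | intermediate
15 | methyl 13,14,15,16-tetranor-5β-labd-7-en-12-oate | COC(=O)C[C@@H]1[C@@]2(C)CCCC(C)(C)[C@H]2CC=C1C | intermediate
16 | methyl 6-oxo-13,14,15,16-tetranor-5β-labd-7-en-12-oate | COC(=O)C[C@@H]1[C@@]2(C)CCCC(C)(C)[C@H]2C(=O)C=C1C | intermediate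
17 | methyl 6α-hydroxy-13,14,15,16-tetranor-5β-labd-7-en-12-oate | COC(=O)C[C@@H]1[C@@]2(C)CCCC(C)(C)[C@H]2[C@@H](O)C=C1C | intermediate
18 | methyl 7α,8α-epoxy-6α-hydroxy-13,14,15,16-tetranor-5β-labdan-12-oate | COC(=O)C[C@@H]1[C@@]2(C)CCCC(C)(C)[C@H]2[C@@H](O)[C@H]3O[C@@]13C | intermediate
19 | 13,14,15,16-tetranor-5β-labdane-6α,8α,12-triol | OCC[C@@H]1[C@@]2(C)CCCC(C)(C)[C@H]2[C@@H](O)C[C@@]1(C)O | intermediate
20 | 6α,8α,12-tris(triethylsilyloxy)-13,14,15,16-tetranor-5β-labdane | CC[Si](CC)(CC)OCC[C@@H]1[C@@]2(C)CCCC(C)(C)[C@H]2[C@@H](O[Si](CC)(CC)CC)C[C@@]1(C)O[Si](CC)(CC)CC | intermediate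
21 | 6α,8α-bis(triethylsilyloxy)-13,14,15,16-tetranor-5β-labdan-12-ol | OCC[C@@H]1[C@@]2(C)CCCC(C)(C)[C@H]2[C@@H](O[Si](CC)(CC)CC)C[C@@]1(C)O[Si](CC)(CC)CC | intermediate
22 | 12-bromo-6α,8α-bis(triethylsilyloxy)-13,14,15,16-tetranor-5β-labdane | BrCC[C@@H]1[C@@]2(C)CCCC(C)(C)[C@H]2[C@@H](O[Si](CC)(CC)CC)C[C@@]1(C)O[Si](CC)(CC)CC | intermediate
23 | (E)-1,4-dibromobut-2-ene | BrC/C=C/CBr | starting material
24 | (E)-1-bromo-4-[(4-methoxybenzyl)oxy]but-2-ene | BrC/C=C/COCc1ccc(OC)cc1 | intermediate
25 | Grignard reagent of 22 (C12–MgBr) | Br[Mg]CC[C@@H]1[C@@]2(C)CCCC(C)(C)[C@H]2[C@@H](O[Si](CC)(CC)CC)C[C@@]1(C)O[Si](CC)(CC)CC | intermediate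
26 | (13R)-16-[(4-methoxybenzyl)oxy]-6α,8α-bis(triethylsilyloxy)-5β-labd-14-ene | C=C[C@H](COCc1ccc(OC)cc1)CC[C@@H]1[C@@]2(C)CCCC(C)(C)[C@H]2[C@@H](O[Si](CC)(CC)CC)C[C@@]1(C)O[Si](CC)(CC)CC | intermediate
27 | (13R)-16-[(4-methoxybenzyl)oxy]-5β-labd-14-ene-6α,8α-diol | C=C[C@H](COCc1ccc(OC)cc1)CC[C@@H]1[C@@]2(C)CCCC(C)(C)[C@H]2[C@@H](O)C[C@@]1(C)O | intermediate
28 | angelic acid, (Z)-2-methylbut-2-enoic acid | C/C=C(/C)C(=O)O | starting material
29 | angelic 2,4,6-trichlorobenzoic anhydride | C/C=C(/C)C(=O)OC(=O)c1c(Cl)cc(Cl)cc1Cl | intermediate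
30 | (13R)-8α-hydroxy-16-[(4-methoxybenzyl)oxy]-5β-labd-14-en-6α-yl (Z)-2-methylbut-2-enoate | C=C[C@H](COCc1ccc(OC)cc1)CC[C@@H]1[C@@]2(C)CCCC(C)(C)[C@H]2[C@@H](OC(=O)/C(C)=C\C)C[C@@]1(C)O | intermediate
31 | CNP0177054.1, (13R)-8α,16-dihydroxy-5β-labd-14-en-6α-yl (Z)-2-methylbut-2-enoate | C=C[C@H](CO)CC[C@@H]1[C@@]2(C)CCCC(C)(C)[C@H]2[C@@H](OC(=O)/C(C)=C\C)C[C@@]1(C)O | target

## Step count and risks

Total step count: 20. Longest linear sequence: 19 steps (steps 1–15 and 17–20, from carvone); step 16 is a one-step side branch.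

Steps most likely to fail:

1. Step 4 (radical ring closure). The C4 radical may be reduced before it cyclises (net hydrogenation of the isopropenyl group), or hydrogen-atom transfer to the vinyl sulfone may compete. Fallback: setting out from 7, HBr (33% in AcOH), CH2Cl2, −10 °C should add in the Markovnikov sense to the isopropenyl group to give the tertiary bromide F1. Slow addition of Bu3SnH with AIBN in benzene at 80 °C then generates the same C4 radical under tin-hydride chain conditions and closes ring A by the same 6-endo Giese mode, coming back to the route at 8.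

2. Step 9 (allylic oxidation). Oxidation may stray to the C9 methine or the C17 methyl, and enolisation of the new ketone toward C5 may erode the cis ring fusion.

3. Step 19 (angelate installation). Z to E isomerisation to the tiglate may occur during acyl transfer, and acylation of the hindered 6α-hydroxyl next to the C4 gem-dimethyl carbon may be slow. Fallback: setting out from 27, acylation with 2-[bis(2,2,2-trifluoroethoxy)phosphoryl]propanoic acid (EDC, DMAP, CH2Cl2) should give the phosphonopropanoate F2, an acyl donor with no alkene geometry to lose. A Still–Gennari olefination with acetaldehyde (KN(SiMe3)2, 18-crown-6, THF, −78 °C, with a second equivalent of base for the free 8-OH) then builds the Z-trisubstituted alkene on the ester, coming back to the route at 30.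

## Further compounds

F1 | step 4 | (5S,6S)-5-(2-bromopropan-2-yl)-2,6-dimethyl-6-[2-(phenylsulfonyl)prop-2-en-1-yl]cyclohex-2-en-1-one | O=C1[C@@](C)(CC(=C)S(=O)(=O)c2ccccc2)[C@@H](C(C)(C)Br)CC=C1C
F2 | step 19 | (13R)-8α-hydroxy-16-[(4-methoxybenzyl)oxy]-5β-labd-14-en-6α-yl 2-[bis(2,2,2-trifluoroethoxy)phosphoryl]propanoate | C=C[C@H](COCc1ccc(OC)cc1)CC[C@@H]1[C@@]2(C)CCCC(C)(C)[C@H]2[C@@H](OC(=O)C(C)P(=O)(OCC(F)(F)F)OCC(F)(F)F)C[C@@]1(C)O
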